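## Retrosynthetic overview

1. Ring names: B is the benzo ring fused to the cycloheptatriene (ring D) and to dihydrofuran E; C is the pentasubstituted benzo ring fused to D and to dihydrofuran F. The last disconnection is global O-demethylation.
2. Rings D and E are opened together. Ring E is not made in its final size: it comes from a spiro-cyclopropane (three atoms) by Cloke–Wilson ring expansion (to five). The cyclopropane forms in the same operation, by intramolecular cyclopropanation of the styryl double bond on ring C by a rhodium carbenoid from an o-quinone diazide of ring B.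
3. Enabling feature: in ring B the furan oxygen and the carbon bonded to C-3 of ring E are ortho, so the pair can be stored as C=O next to C=N2. C-2 of ring E carries a 4-methoxyphenyl donor, so the cyclopropane bond from the spiro carbon to it ionises toward re-aromatised ring B. The cis-triarylethene of ring D holds the styryl bond within a seven-membered reach of the carbene carbon.
4. The triarylethene comes from two Suzuki couplings on the gem-dibromoalkene of a 3-hydroxy-5-methoxy-2-nitrobenzaldehyde unit (ring B): first 4-methoxyphenyl trans to ring B, then the ring C boronate cis to it.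
5. The ring C fragment is a 7-borylated trans-2,3-diaryl-dihydrobenzofuran (ring F) made by enantioselective carbene C–H insertion. Order of ring formation: F, then D with the cyclopropane, then E.

Key step: step 17

Assumption: the senses of induction of Rh2(R-PTAD)4 (dirhodium tetrakis[(R)-(1-adamantyl)(phthalimido)acetate], step 7) and Rh2(S-PTTL)4 (dirhodium tetrakis[N-phthaloyl-(S)-tert-leucinate], step 17) are taken as drawn (otherwise the enantiomeric catalyst is used), and the insertion of step 7 is taken to be cis-selective.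

## Route

Step 1
Reactants: 1 4-bromo-3,5-dimethoxybenzaldehyde
Product: 2 2,4-dibromo-3,5-dimethoxybenzaldehyde
Conditions: NBS (1.05 equiv), DMF, 23 → 50 °C
Reagents that add atoms: N-bromosuccinimide, O=C1CCC(=O)N1Br
Why: Electrophilic aromatic bromination, in which the two free ring positions of 1 are equivalent by symmetry and activated by the methoxy groups, so monobromination can give only 2.

Step 2
Reactants: 2 2,4-dibromo-3,5-dimethoxybenzaldehyde; 3 diethyl (4-methoxybenzyl)phosphonate
Product: 4 2,4-dibromo-1,3-dimethoxy-5-[(E)-2-(4-methoxyphenyl)ethenyl]benzene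
Conditions: NaH, THF, 0 → 23 °C
Reagents that add atoms: none
Why: Horner–Wadsworth–Emmons olefination of an aryl aldehyde with a benzylic phosphonate, which should give the (E)-stilbene.

Step 3
Reactants: 4 dibromostilbene; 5 3,5-dimethoxybenzoyl chloride
Product: 7 {3-bromo-2,6-dimethoxy-4-[(E)-2-(4-methoxyphenyl)ethenyl]phenyl}(3,5-dimethoxyphenyl)methanone, via aryllithium 6 (not isolated)
Conditions: n-BuLi (1.0 equiv), THF, −78 °C, 20 min; then 5, −78 → 0 °C
Reagents that add atoms: none
Why: Bromine–lithium exchange under equilibrating conditions should select the bromine between the two methoxy groups (the more stabilised aryllithium), and acylation of this hindered aryllithium by an aroyl chloride should stop at the diaryl ketone.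

Step 4
Reactants: 7 dimethoxy ketone
Product: 8 {3-bromo-2-hydroxy-6-methoxy-4-[(E)-2-(4-methoxyphenyl)ethenyl]phenyl}(3,5-dimethoxyphenyl)methanone
Conditions: BCl3 (1.1 equiv), CH2Cl2, −78 → −10 °C; then H2O
Reagents that add atoms: none
Why: Carbonyl-assisted O-demethylation with BCl3, in which the ortho methoxy group squeezed between bromine and the ketone is twisted out of conjugation, is the more Lewis basic and should be cleaved first, while the other ortho methoxy group and the three non-chelating methyl ethers stay.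

Step 5
Reactants: 8 bromophenol ketone; 9 4-methoxybenzyl chloride
Product: 10 {3-bromo-6-methoxy-2-[(4-methoxybenzyl)oxy]-4-[(E)-2-(4-methoxyphenyl)ethenyl]phenyl}(3,5-dimethoxyphenyl)methanone
Conditions: K2CO3, NaI (10 mol %), DMF, 60 °C
Reagents that add atoms: none
Why: Williamson ether synthesis on the acidic phenol, which installs the benzylic CH2 that becomes C-2 of ring F.

Step 6
Reactants: 10 benzyl ether ketone
Product: 11 hydrazone of 10
Conditions: N2H4·H2O (10 equiv), AcOH (cat.), EtOH, 90 °C, sealed tube under N2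
Reagents that add atoms: hydrazine hydrate, NN.O
Why: Condensation of a diaryl ketone with hydrazine to the N-unsubstituted hydrazone, for which the small alpha-effect nucleophile suits the doubly ortho-substituted carbonyl group and no other group of 10 should react.

Step 7
Reactants: 11 hydrazone
Product: 13 (2S,3R)-7-bromo-3-(3,5-dimethoxyphenyl)-4-methoxy-2-(4-methoxyphenyl)-6-[(E)-2-(4-methoxyphenyl)ethenyl]-2,3-dihydro-1-benzofuran, via diaryldiazomethane 12 (not isolated)
Conditions: MnO2, CH2Cl2, 0 °C, filter; then Rh2(R-PTAD)4 (1 mol %), CH2Cl2, −20 → 23 °C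
Reagents that add atoms: none
Why: Oxidation of the hydrazone to the diaryldiazomethane and enantioselective intramolecular C–H insertion of the donor/donor rhodium carbenoid into the activated 4-methoxybenzylic O–CH2 bond (1,5-insertion), in which the chiral carboxylate ligands should set C-3 as R and the concerted insertion should give the cis ring (C-2 S).

Step 8
Reactants: 13 cis-dihydrobenzofuran
Product: 14 (2R,3R)-7-bromo-3-(3,5-dimethoxyphenyl)-4-methoxy-2-(4-methoxyphenyl)-6-[(E)-2-(4-methoxyphenyl)ethenyl]-2,3-dihydro-1-benzofuran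
Conditions: CF3CO2H (5 equiv), CH2Cl2, 0 → 23 °C
Reagents that add atoms: none
Why: Acid-mediated epimerisation at C-2 by reversible ionisation of the 4-methoxybenzylic C–O bond and re-closure to the thermodynamically preferred trans ring, so that the untouched C-3 (R) dictates C-2 (R).

Step 9
Reactants: 14 trans-bromide
Product: 16 2-{(2R,3R)-3-(3,5-dimethoxyphenyl)-4-methoxy-2-(4-methoxyphenyl)-6-[(E)-2-(4-methoxyphenyl)ethenyl]-2,3-dihydro-1-benzofuran-7-yl}-4,4,5,5-tetramethyl-1,3,2-dioxaborolane, via aryllithium 15 (not isolated)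
Conditions: n-BuLi, THF, −78 °C; then iPrOBpin, −78 → 23 °C; then H2O
Reagents that add atoms: 2-isopropoxy-4,4,5,5-tetramethyl-1,3,2-dioxaborolane, CC(C)OB1OC(C)(C)C(C)(C)O1
Why: Bromine–lithium exchange followed by electrophilic borylation, where exchange at −78 °C should outrun deprotonation and the two stereocentres are not involved.

Step 10
Reactants: 17 3,5-dimethoxybenzaldehyde
Product: 18 3,5-dimethoxy-2-nitrobenzaldehyde
Conditions: HNO3 (65 %, 1.1 equiv), AcOH, 0 → 10 °C
Reagents that add atoms: nitric acid, O[N+](=O)[O-]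
Why: Electrophilic nitration, which should prefer the position between the formyl and a methoxy group (para to the other methoxy group) over the crowded position between the two methoxy groups.

Step 11
Reactants: 18 nitroaldehyde
Product: 19 1-(2,2-dibromoethenyl)-3,5-dimethoxy-2-nitrobenzene
Conditions: CBr4 (2 equiv), PPh3 (4 equiv), CH2Cl2, 0 °C
Reagents that add atoms: carbon tetrabromide, BrC(Br)(Br)Br
Why: Ramirez dibromo-olefination (first stage of the Corey–Fuchs sequence) of the aldehyde by the ylide Ph3P=CBr2, to which the nitro group is inert.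

Step 12
Reactants: 19 dibromoalkene
Product: 20 3-(2,2-dibromoethenyl)-5-methoxy-2-nitrophenol
Conditions: AlCl3 (1.5 equiv), CH2Cl2, 0 → 23 °C; then aq. HCl
Reagents that add atoms: none
Why: Lewis-acid O-demethylation directed by chelation to the nitro group, a known selectivity of 2-nitroanisoles, which should free only the oxygen ortho to nitrogen, the one that ends in ring E.

Step 13
Reactants: 20 dibromoalkene nitrophenol; 21 (4-methoxyphenyl)boronic acid
Product: 22 3-[(Z)-2-bromo-2-(4-methoxyphenyl)ethenyl]-5-methoxy-2-nitrophenol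
Conditions: Pd2(dba)3 (2.5 mol %), tri(2-furyl)phosphine (15 mol %), Na2CO3 (aq., 3 equiv), 1,4-dioxane, 65 °C
Reagents that add atoms: none
Why: Stereoselective Suzuki–Miyaura mono-coupling of a 1,1-dibromoalkene, in which oxidative addition should take place at the less hindered C–Br bond trans to ring B, so the 4-methoxyphenyl group enters trans to ring B and the (Z)-bromoalkene remains.

Step 14
Reactants: 16 benzofuranyl boronate; 22 (Z)-bromoalkene
Product: 23 3-[(Z)-2-{benzofuran-7-yl group of 16}-2-(4-methoxyphenyl)ethenyl]-5-methoxy-2-nitrophenol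
Conditions: Pd(OAc)2 (5 mol %), SPhos (10 mol %), K3PO4 (4 equiv), toluene/H2O (10:1), 90 °C
Reagents that add atoms: none
Why: Suzuki–Miyaura coupling of an alkenyl bromide with a hindered aryl boronate under a dialkylbiarylphosphine ligand, which should proceed with retention of alkene geometry and so place ring C cis to ring B.

Step 15
Reactants: 23 nitrophenol
Product: 24 2-amino-3-[(Z)-2-{benzofuran-7-yl group of 16}-2-(4-methoxyphenyl)ethenyl]-5-methoxyphenol
Conditions: Fe powder (6 equiv), NH4Cl, EtOH/H2O (4:1), 70 °C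
Reagents that add atoms: none
Why: Chemoselective Béchamp-type reduction of the nitro group to the amine, which should leave both alkenes, the aryl ethers and ring F untouched.

Step 16
Reactants: 24 aminophenol
Product: 25 6-diazo-3-methoxy-5-[(Z)-2-{benzofuran-7-yl group of 16}-2-(4-methoxyphenyl)ethenyl]cyclohexa-2,4-dien-1-one
Conditions: t-BuONO (1.2 equiv), MeCN/THF, 0 °C, dark
Reagents that add atoms: tert-butyl nitrite, CC(C)(C)ON=O
Why: Diazotisation of an o-aminophenol under near-neutral conditions, in which the diazonium ion should at once lose the phenolic proton to give the neutral o-quinone diazide.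

Step 17
Reactants: 25 o-quinone diazide
Product: 27 heptamethyl ether of CNP0325907.1, via spirocyclopropyl dienone 26 (not isolated)
Conditions: Rh2(S-PTTL)4 (2 mol %), CH2Cl2, syringe-pump addition of 25 (final 0.005 M), −20 → 23 °C; then Sc(OTf)3 (5 mol %), 23 °C
Reagents that add atoms: none
Why: Proposed new method: loss of N2 from 25 should give an electrophilic rhodium carbenoid at the ring B carbon next to the carbonyl group, which adds to the styryl double bond in an intramolecular [2+1] cyclopropanation, bonding to the alkene carbon on ring C (7-exo closure of ring D) and to the 4-methoxybenzylic carbon to give the spiro[2.5]octadienone 26. In 26 the three-membered ring is a donor–acceptor cyclopropane (4-methoxyphenyl donor, dienone acceptor), so the bond from the spiro carbon to the 4-methoxybenzylic carbon should ionise and the carbonyl oxygen should close onto that carbon (Cloke–Wilson ring expansion from three to five atoms, ring E closing by O-attack on the benzylic cation), driven by re-aromatisation of ring B. The closest known reactions are the divalent-rhodium-catalysed cyclopropanation and formal [3+2] annulation of styrenes with quinone diazides and 2-diazo-1,3-diketones and the Cloke–Wilson rearrangement of acyl cyclopropanes to 2,3-dihydrofurans; new are the intramolecular, seven-membered-ring-forming setting and the 1,2-diaryl alkene. C-3 of ring E is set in the cyclopropanation by the alkene face taken, which the chiral carboxylate ligands should control (ring F is too remote to matter, and a minor epimer would be a separable diastereomer); C-2 follows from the E geometry of the alkene, which puts the two aryl groups trans on the cyclopropane, and the ring expansion keeps or, through the benzylic cation and the Lewis acid, restores the trans relationship. The step needs chemoselectivity for this alkene over Wolff rearrangement, the ether oxygen of ring F and the triarylethene, secured by metal catalysis in the dark, by the Z-triarylethene that holds the styryl carbon within reach and by the polarity match of carbenoid and 4-methoxystyrene; the regioselectivity of ring opening is secured by the 4-methoxyphenyl group, which makes only one cyclopropane bond ionisable.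

Step 18
Reactants: 27 heptamethyl ether
Product: 28 CNP0325907.1
Conditions: BBr3 (20 equiv), CH2Cl2, −78 → 23 °C; then H2O
Reagents that add atoms: none
Why: Lewis-acid cleavage of the seven aryl methyl ethers (global O-demethylation), during which both dihydrofurans are already trans, so reversible C–O ionisation should not change any configuration.

## Compound list

1 | 4-bromo-3,5-dimethoxybenzaldehyde | COc1cc(C=O)cc(OC)c1Br | starting material
2 | 2,4-dibromo-3,5-dimethoxybenzaldehyde | O=Cc1cc(OC)c(Br)c(OC)c1Br | intermediate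
3 | diethyl (4-methoxybenzyl)phosphonate | CCOP(=O)(Cc1ccc(OC)cc1)OCC | starting material
4 | 2,4-dibromo-1,3-dimethoxy-5-[(E)-2-(4-methoxyphenyl)ethenyl]benzene | COc1ccc(cc1)/C=C/c2cc(OC)c(Br)c(OC)c2Br | intermediate
5 | 3,5-dimethoxybenzoyl chloride | COc1cc(cc(OC)c1)C(Cl)=O | starting material
6 | {3-bromo-2,6-dimethoxy-4-[(E)-2-(4-methoxyphenyl)ethenyl]phenyl}lithium | COc1ccc(cc1)/C=C/c2cc(OC)c([Li])c(OC)c2Br | intermediate
7 | {3-bromo-2,6-dimethoxy-4-[(E)-2-(4-methoxyphenyl)ethenyl]phenyl}(3,5-dimethoxyphenyl)methanone | COc1ccc(cc1)/C=C/c2cc(OC)c(C(=O)c3cc(OC)cc(OC)c3)c(OC)c2Br | intermediate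
8 | {3-bromo-2-hydroxy-6-methoxy-4-[(E)-2-(4-methoxyphenyl)ethenyl]phenyl}(3,5-dimethoxyphenyl)methanone | COc1ccc(cc1)/C=C/c2cc(OC)c(C(=O)c3cc(OC)cc(OC)c3)c(O)c2Br | intermediate
9 | 4-methoxybenzyl chloride | COc1ccc(CCl)cc1 | starting material
10 | {3-bromo-6-methoxy-2-[(4-methoxybenzyl)oxy]-4-[(E)-2-(4-methoxyphenyl)ethenyl]phenyl}(3,5-dimethoxyphenyl)methanone | COc1ccc(cc1)/C=C/c2cc(OC)c(C(=O)c3cc(OC)cc(OC)c3)c(OCc4ccc(OC)cc4)c2Br | intermediate
11 | hydrazone (C=N–NH2) of ketone 10 | COc1ccc(cc1)/C=C/c2cc(OC)c(C(=NN)c3cc(OC)cc(OC)c3)c(OCc4ccc(OC)cc4)c2Br | intermediate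
12 | {3-bromo-6-methoxy-2-[(4-methoxybenzyl)oxy]-4-[(E)-2-(4-methoxyphenyl)ethenyl]phenyl}(3,5-dimethoxyphenyl)diazomethane | COc1ccc(cc1)/C=C/c2cc(OC)c(C(=[N+]=[N-])c3cc(OC)cc(OC)c3)c(OCc4ccc(OC)cc4)c2Br | intermediate
13 | (2S,3R)-7-bromo-3-(3,5-dimethoxyphenyl)-4-methoxy-2-(4-methoxyphenyl)-6-[(E)-2-(4-methoxyphenyl)ethenyl]-2,3-dihydro-1-benzofuran (cis) | COc1ccc(cc1)/C=C/c2cc(OC)c3c(c2Br)O[C@H](c4ccc(OC)cc4)[C@@H]3c5cc(OC)cc(OC)c5 | intermediate
14 | (2R,3R)-7-bromo-3-(3,5-dimethoxyphenyl)-4-methoxy-2-(4-methoxyphenyl)-6-[(E)-2-(4-methoxyphenyl)ethenyl]-2,3-dihydro-1-benzofuran (trans) | COc1ccc(cc1)/C=C/c2cc(OC)c3c(c2Br)O[C@@H](c4ccc(OC)cc4)[C@@H]3c5cc(OC)cc(OC)c5 | intermediate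
15 | 7-lithio analogue of 14 (Li in place of Br) | COc1ccc(cc1)/C=C/c2cc(OC)c3c(c2[Li])O[C@@H](c4ccc(OC)cc4)[C@@H]3c5cc(OC)cc(OC)c5 | intermediate
16 | 2-{(2R,3R)-3-(3,5-dimethoxyphenyl)-4-methoxy-2-(4-methoxyphenyl)-6-[(E)-2-(4-methoxyphenyl)ethenyl]-2,3-dihydro-1-benzofuran-7-yl}-4,4,5,5-tetramethyl-1,3,2-dioxaborolane | COc1ccc(cc1)/C=C/c2cc(OC)c3c(c2B4OC(C)(C)C(C)(C)O4)O[C@@H](c5ccc(OC)cc5)[C@@H]3c6cc(OC)cc(OC)c6 | intermediate
17 | 3,5-dimethoxybenzaldehyde | COc1cc(C=O)cc(OC)c1 | starting material
18 | 3,5-dimethoxy-2-nitrobenzaldehyde | COc1cc(OC)c([N+](=O)[O-])c(C=O)c1 | intermediate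
19 | 1-(2,2-dibromoethenyl)-3,5-dimethoxy-2-nitrobenzene | COc1cc(OC)c([N+](=O)[O-])c(C=C(Br)Br)c1 | intermediate
20 | 3-(2,2-dibromoethenyl)-5-methoxy-2-nitrophenol | COc1cc(O)c([N+](=O)[O-])c(C=C(Br)Br)c1 | intermediate
21 | (4-methoxyphenyl)boronic acid | COc1ccc(cc1)B(O)O | starting material
22 | 3-[(Z)-2-bromo-2-(4-methoxyphenyl)ethenyl]-5-methoxy-2-nitrophenol | COc1ccc(cc1)/C(Br)=C/c2cc(OC)cc(O)c2[N+](=O)[O-] | intermediate
23 | 3-[(Z)-2-{(2R,3R)-3-(3,5-dimethoxyphenyl)-4-methoxy-2-(4-methoxyphenyl)-6-[(E)-2-(4-methoxyphenyl)ethenyl]-2,3-dihydro-1-benzofuran-7-yl}-2-(4-methoxyphenyl)ethenyl]-5-methoxy-2-nitrophenol | COc1ccc(cc1)/C(=C/c2cc(OC)cc(O)c2[N+](=O)[O-])c3c(/C=C/c4ccc(OC)cc4)cc(OC)c5c3O[C@@H](c6ccc(OC)cc6)[C@@H]5c7cc(OC)cc(OC)c7 | intermediate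
24 | 2-amino analogue of 23 (NH2 in place of NO2) | COc1ccc(cc1)/C(=C/c2cc(OC)cc(O)c2N)c3c(/C=C/c4ccc(OC)cc4)cc(OC)c5c3O[C@@H](c6ccc(OC)cc6)[C@@H]5c7cc(OC)cc(OC)c7 | intermediate
25 | 6-diazo-3-methoxy-5-[(Z)-2-{benzofuran-7-yl group of 16}-2-(4-methoxyphenyl)ethenyl]cyclohexa-2,4-dien-1-one | COc1ccc(cc1)/C(=C/C2=CC(OC)=CC(=O)C2=[N+]=[N-])c3c(/C=C/c4ccc(OC)cc4)cc(OC)c5c3O[C@@H](c6ccc(OC)cc6)[C@@H]5c7cc(OC)cc(OC)c7 | intermediate
26 | spirocyclopropyl dienone: the former diazo carbon (spiro, R) is bonded to both carbons of the former styryl bond, ring D is closed, the cyclopropane CH on ring C is S and the CH bearing 4-methoxyphenyl is S (aryl groups trans); ring F (2R,3R) | COc1ccc(cc1)C2=CC3=CC(OC)=CC(=O)[C@]34[C@@H]([C@H]4c5ccc(OC)cc5)c6cc(OC)c7c(c62)O[C@@H](c8ccc(OC)cc8)[C@@H]7c9cc(OC)cc(OC)c9 | intermediate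
27 | heptamethyl ether of CNP0325907.1 (all seven OH as OMe; ring E: O–CH(aryl) S and CH S, trans; ring F: 2R,3R, trans) | COc1ccc(cc1)C2=Cc3cc(OC)cc4c3[C@H](c5cc(OC)c6c(c52)O[C@@H](c7ccc(OC)cc7)[C@@H]6c8cc(OC)cc(OC)c8)[C@@H](c9ccc(OC)cc9)O4 | intermediate
28 | CNP0325907.1 (heptaphenol; configurations as in 27) | Oc1ccc(C2=Cc3cc(O)cc4c3[C@H](c3cc(O)c5c(c32)O[C@@H](c2ccc(O)cc2)[C@@H]5c2cc(O)cc(O)c2)[C@@H](c2ccc(O)cc2)O4)cc1 | target

## Step count and risks

Total step count: 18. Longest linear sequence: 14 steps (steps 1–9, then 14–18); the ring B fragment takes steps 10–13.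

Steps most likely to fail:

1. Step 17. The carbenoid may be intercepted by the ether oxygen of ring F (oxonium ylide, then a Stevens-type shift), it may dimerise, or the face selectivity of the cyclopropanation may be poor. Fallback with known chemistry, setting out from 24 and coming back at 27: the aminophenol 24 is diazotised (NaNO2, aq. HCl/MeCN, 0 °C) to the diazonium chloride F1, which with KI gives the iodophenol F2 (Sandmeyer-type iodination). An intramolecular Heck reaction of F2 (Pd(OAc)2, P(o-tol)3, K2CO3, DMF, 90 °C; 7-exo carbopalladation of the styryl bond, then beta-hydride elimination) should close ring D and leave the 4-methoxybenzylidene phenol F3. A Brønsted acid (p-TsOH, CH2Cl2, 23 °C) then protonates the alkene carbon on ring D, and the phenol closes onto the 4-methoxybenzylic cation to the trans ring E. This gives 27 together with the diastereomer F4, in which both centres of ring E are inverted; F4 is removed by chromatography.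

2. Step 7. Condensation and oxidation at the doubly ortho-substituted ketone may be slow, insertion may go into the neighbouring methoxy C–H bond, or enantioselectivity may erode. Fallback setting out from 8 and coming back at 14: ketone 8 is reduced (NaBH4, MeOH/THF) to the 2-hydroxybenzhydrol F5, which with sodium 4-methylbenzenesulfinate and formic acid gives the sulfone F6. K2CO3 eliminates sulfinate from F6 to the o-quinone methide F7, which is trapped in a formal [4+1] annulation by the ylide of dimethyl(4-methoxybenzyl)sulfonium chloride F8 (made from 9 and dimethyl sulfide). Conjugate addition and SN2 ring closure should give the trans-dihydrobenzofuran as the racemate, 14 and its enantiomer F9, and 14 is taken by preparative HPLC on a chiral stationary phase.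

3. Step 4. Discrimination between the two ortho methyl ethers may be poor, or both may be cleaved. Fallback setting out from 7 and coming back at 10: both methyl ethers flanking the ketone are cleaved with excess BCl3 (CH2Cl2, 0 → 23 °C) to the diol F10. The more acidic hydroxyl, the one next to bromine, is alkylated with 9 and one equivalent of KHCO3 (DMF, 40 °C) to the mono-ether F11. The remaining hydroxyl is methylated (MeI, K2CO3, acetone) to give 10.

## Further compounds

F1 | step 17 | diazonium chloride from 24 (N2+ in place of NH2) | COc1ccc(cc1)/C(=C/c2cc(OC)cc(O)c2[N+]#N)c3c(/C=C/c4ccc(OC)cc4)cc(OC)c5c3O[C@@H](c6ccc(OC)cc6)[C@@H]5c7cc(OC)cc(OC)c7.[Cl-]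
F2 | step 17 | 2-iodo analogue of 24 (I in place of NH2) | COc1ccc(cc1)/C(=C/c2cc(OC)cc(O)c2I)c3c(/C=C/c4ccc(OC)cc4)cc(OC)c5c3O[C@@H](c6ccc(OC)cc6)[C@@H]5c7cc(OC)cc(OC)c7
F3 | step 17 | Heck product: ring D closed, exocyclic 4-methoxybenzylidene on ring D, free phenol on ring B, ring F (2R,3R) | COc1ccc(cc1)C2=Cc3cc(OC)cc(O)c3C(=Cc4ccc(OC)cc4)c5cc(OC)c6c(c52)O[C@@H](c7ccc(OC)cc7)[C@@H]6c8cc(OC)cc(OC)c8
F4 | step 17 | diastereomer of 27 with both centres of ring E inverted (R,R) | COc1ccc(cc1)C2=Cc3cc(OC)cc4c3[C@@H](c5cc(OC)c6c(c52)O[C@@H](c7ccc(OC)cc7)[C@@H]6c8cc(OC)cc(OC)c8)[C@H](c9ccc(OC)cc9)O4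
F5 | step 7 | {3-bromo-2-hydroxy-6-methoxy-4-[(E)-2-(4-methoxyphenyl)ethenyl]phenyl}(3,5-dimethoxyphenyl)methanol (racemic) | COc1ccc(cc1)/C=C/c2cc(OC)c(C(O)c3cc(OC)cc(OC)c3)c(O)c2Br
F6 | step 7 | 4-methylphenyl sulfone of F5 (SO2Tol in place of the carbinol OH) | COc1ccc(cc1)/C=C/c2cc(OC)c(C(c3cc(OC)cc(OC)c3)S(=O)(=O)c4ccc(C)cc4)c(O)c2Br
F7 | step 7 | o-quinone methide from F6 (ring C as 6-(3,5-dimethoxybenzylidene)cyclohexa-2,4-dienone) | COc1ccc(cc1)/C=C/C2=C(Br)C(=O)C(=Cc3cc(OC)cc(OC)c3)C(OC)=C2
F8 | step 7 | dimethyl(4-methoxybenzyl)sulfonium chloride | C[S+](C)Cc1ccc(OC)cc1.[Cl-]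
F9 | step 7 | (2S,3S) enantiomer of 14 | COc1ccc(cc1)/C=C/c2cc(OC)c3c(c2Br)O[C@H](c4ccc(OC)cc4)[C@H]3c5cc(OC)cc(OC)c5
F10 | step 4 | {3-bromo-2,6-dihydroxy-4-[(E)-2-(4-methoxyphenyl)ethenyl]phenyl}(3,5-dimethoxyphenyl)methanone | COc1ccc(cc1)/C=C/c2cc(O)c(C(=O)c3cc(OC)cc(OC)c3)c(O)c2Br
F11 | step 4 | {3-bromo-6-hydroxy-2-[(4-methoxybenzyl)oxy]-4-[(E)-2-(4-methoxyphenyl)ethenyl]phenyl}(3,5-dimethoxyphenyl)methanone | COc1ccc(cc1)/C=C/c2cc(O)c(C(=O)c3cc(OC)cc(OC)c3)c(OCc4ccc(OC)cc4)c2Br
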